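**Slow feed.** The slowness of a feed sets a rate that can be held against another rate, and dawn is a flask in which to do so: its first end groups stand in the flask from the start while second end groups trickle in.

| flask | first end groups | second end groups | remark | time |
|---|---|---|---|---|
| beta | 2 mM | 2 mM | run made earlier |  |
| delta | 1.3 mM | 2 mM | run made earlier |  |
| theta | 3 mM | 2 mM | run made earlier |  |
| zeta | 2 mM | 1 mM | run made earlier |  |
| winter | 2.0 mM | 2.00 mM | everything together at the start | 2.0 min |
| dawn | 2.0 mM | 2.00 mM (fed, over 80 s) | all else is in the flask from the start; the feed brings no volume worth counting | 2.0 min |
| spring | 2.0 mM (fed, over 8.0 s) | 2.00 mM | all else is in the flask from the start; the feed brings no volume worth counting | 2.0 min |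
| noon | 2.0 mM (fed, over 80 s) | 2.00 mM | all else is in the flask from the start; the feed brings no volume worth counting | 2.0 min |

- beta (time / s: homo dimer / %, links / %): 20.0: 50, 38; 40.0: 49, 42; 50.0: 47, 41; 80.0: 49, 41
- delta (time / s: homo dimer / %, links / %): 10.0: 37, 45; 12.0: 38, 48; 30.0: 36, 49; 80.0: 40, 50
- theta (time / s: homo dimer / %, links / %): 10.0: 60, 28; 25.0: 56, 32; 50.0: 59, 31; 80.0: 57, 30
- zeta (time / s: homo dimer / %, links / %): 10.0: 61, 19; 25.0: 61, 21; 50.0: 61, 23; 80.0: 62, 22

(readings scatter by 1.5 percentage points)

- percentages count the first end groups that a species holds: one homo dimer counts as two
- links is meant together with its crystals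
- solid, in amounts per volume of the solution: crystals
- candidate steps: first end groups + second end groups -> links; first end groups + second end groups -> rings; 2 first end groups -> homo dimer; crystals <-> links

- the flask that comes out highest in amount of homo dimer, in percent of the first end groups charged, or "all alike" when all lie within 1.5 percentage points (winter / dawn / spring / noon / all alike)
- homo dimer at the end, in percent of the first end groups charged, winter
- homo dimer at the end, in percent of the first end groups charged, dawn
- homo dimer at the end, in percent of the first end groups charged, spring
- homo dimer at the end, in percent of the first end groups charged, noon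

**Runs so far.** In beta, which has winter's charges, homo dimer stays between 47% and 50% from 20.0 s on, so that batch is over early.

**Rate reckoning.** This reckoning, separate from the forecast, borrows its loose 0.3 per mM per second for the dimer step. Dawn's first end groups then start by dimerising at 2.40 mM s⁻¹, while the feed supplies 0.0250 mM s⁻¹. Their ratio, a Damköhler number that sets reaction against feed, is 96.0, so the dimer rate starts far above the feed rate. Nothing slows the feed, but the dimer rate goes with [first end groups] squared, so to slow by that ratio [first end groups] must fall by its square root. The crossing share, the fraction of first end groups still unspent when the dimer rate has slowed to the feed rate, is therefore 10.2%. Counting that share as lost to links and rings leaves 89.8% homo dimer in dawn.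

**The forecast.** It expects 49% in winter, 88% in dawn, 26% in spring and 16% in noon, with dawn highest, because “A sits almost alone and dimerises within seconds”. Its dawn figure stands a little below the 89.8% of the reckoning above.

**The result.** Homo dimer ends at 49.0% in winter, 81.6% in dawn, 37.3% in spring and 16.7% in noon, so dawn is highest.

    first end groups + second end groups → links (k = 110 M⁻¹ s⁻¹)
    first end groups + second end groups → rings, rate k2*[first end groups] as long as [second end groups] is above zero (k = 0.0420 s⁻¹)
    2 first end groups → homo dimer (k = 130 M⁻¹ s⁻¹)
    crystals ⇌ links, rate k4*(cs4 - [links]) while solid is left; crystals form when [links] > cs4 (solubility = 0.110 mM, k = 4.90 s⁻¹)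

**Neighbouring flask.** With the dimer constant above, dawn's crossing share becomes 15.5%, less than the 18.4% of first end groups that dawn leaves outside homo dimer. The neighbour of dawn charged with 3.4 mM of first end groups keeps the same feed, so its rate ratio grows by a factor of 2.89 and its crossing share shrinks to 9.12%. That reckons 90.9% homo dimer for the neighbour flask, which ends with rings at 9.40%, links at 1.99% and homo dimer at 88.6%.

The earlier runs and the new flask stem from a simulated flask with made-up constants; the scatter is artificial.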